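## Retrosynthetic overview
1. The phenol is unmasked last by hydrogenolysis of an aryl benzyl ether.
2. The THF ring and the tertiary ether stereocentre are formed last, in a proposed new catalyst-controlled HAT/radical-polar-crossover 5-exo hydroalkoxylation of a cis-β-hydroxy-γ-lactone carrying a 1,1-disubstituted alkene.
3. The cis-4-hydroxy-5-methyl-5-allyl-γ-lactone (first ring) comes from chelation-controlled addition of a 2-(ω-arylalkyl)allylzinc to an (S)-α-PMB-oxy methyl ketone ester, followed by lactonisation.
4. The ketone ester comes from Brown allylation of methacrolein (which sets the carbinol stereocentre), then oxidative cleavage. The allyl chloride comes from 11-bromoundecanol by Kumada coupling, Appel bromination and Cu-catalysed coupling with 3-chloro-2-(chloromethyl)propene.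

Assumptions (one line each):
- The chain is 12 CH2 groups, as written in the target SMILES.
- (−)-B-allyldiisopinocampheylborane (from (+)-α-pinene) attacks the Si face of methacrolein and gives the (S)-alcohol; if not, use the reagent from (−)-α-pinene.
- The Co(salen) enantiomer in Step 12 is whichever one delivers the drawn diastereomer.

## Route

**Step 1**
Reactants: 1 (11-bromoundecan-1-ol); 2 (1-(benzyloxy)-4-bromobenzene, used as its Grignard)
Product: 3 (11-[4-(benzyloxy)phenyl]undecan-1-ol)
Conditions: (a) 2, Mg, THF, reflux → ArMgBr; (b) 1 (ArMgBr 2.2 equiv), Li2CuCl4 (5 mol%), THF, −10 °C → rt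
Reagents that add atoms: none beyond the numbered reactants
Why: Cu-catalysed Kumada sp2–sp3 coupling; the alkoxide formed from the free OH is inert and the benzyl ether survives.

**Step 2**
Reactants: 3
Product: 4 (1-(benzyloxy)-4-(11-bromoundecyl)benzene)
Conditions: CBr4, PPh3, CH2Cl2, 0 °C → rt
Reagents that add atoms: CBr4, BrC(Br)(Br)Br (supplies Br)
Why: Appel bromination of a primary alcohol; no stereocentres are involved.

**Step 3**
Reactants: 4; 5 (3-chloro-2-(chloromethyl)prop-1-ene, 3 equiv)
Product: 6 (1-(benzyloxy)-4-[13-(chloromethyl)tetradec-13-en-1-yl]benzene)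
Conditions: (a) Mg, THF, 50 °C → Grignard of 4; (b) Grignard added to 5, Li2CuCl4 (5 mol%), THF, −20 → 0 °C
Reagents that add atoms: none beyond the numbered reactants
Why: Cu-catalysed SN2 (or SN2′, which gives the same product by symmetry) of an alkyl Grignard on a bis-allylic chloride; excess 5 suppresses double alkylation and leaves the allylic chloride for zinc insertion.

**Step 4**
Reactants: 7 (methacrolein); 8 ((−)-B-allyldiisopinocampheylborane, from (+)-α-pinene)
Product: 9 ((S)-2-methylhexa-1,5-dien-3-ol)
Conditions: 8, Et2O, −78 °C; then NaOH, H2O2, 0 °C → rt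
Reagents that add atoms: none beyond reactant 8, which delivers the allyl group
Why: Brown asymmetric allylboration through a chair transition state; the Ipc2B reagent attacks the Si face and sets the (S) carbinol centre, which becomes C-4 of the lactone ring.

**Step 5**
Reactants: 9; 10 (4-methoxybenzyl chloride)
Product: 11 (1-methoxy-4-{[(S)-2-methylhexa-1,5-dien-3-yloxy]methyl}benzene)
Conditions: NaH, TBAI (cat.), THF/DMF, 0 °C → rt
Reagents that add atoms: none beyond reactant 10
Why: Williamson etherification with PMB, which is needed both for chelation in Step 9 and for orthogonal removal in Step 11; the stereocentre is untouched.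

**Step 6**
Reactants: 11
Product: 12 ((S)-3-[(4-methoxybenzyl)oxy]-4-oxopentanal)
Conditions: OsO4 (2 mol%), NaIO4 (8 equiv), 2,6-lutidine (4 equiv), dioxane/H2O 3:1, rt; the crude is used immediately
Reagents that add atoms: NaIO4, [Na+].[O-]I(=O)(=O)=O (supplies the carbonyl oxygens)
Why: Lemieux–Johnson cleavage of both alkenes gives the methyl ketone (from the isopropenyl group) and the aldehyde (from the allyl group), and leaves the PMB ether intact.

**Step 7**
Reactants: 12
Product: 13 ((S)-3-[(4-methoxybenzyl)oxy]-4-oxopentanoic acid)
Conditions: NaClO2, NaH2PO4, 2-methylbut-2-ene, tBuOH/H2O, rt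
Reagents that add atoms: NaClO2, [Na+].[O-]Cl=O (supplies O)
Why: Pinnick oxidation of the aldehyde to the acid; the alkene scavenger protects the PMB arene from HOCl, and the ketone and the α-alkoxy stereocentre survive the mildly acidic buffer.

**Step 8**
Reactants: 13
Product: 14 (methyl (S)-3-[(4-methoxybenzyl)oxy]-4-oxopentanoate)
Conditions: TMSCHN2, MeOH/PhMe, 0 °C
Reagents that add atoms: TMSCHN2, C[Si](C)(C)C=[N+]=[N-] (supplies the ester CH3)
Why: Neutral methyl esterification that avoids the β-elimination and epimerisation a base would cause.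

**Step 9**
Reactants: 14; 6 (converted in situ to allylzinc chloride)
Product: 15 (methyl (3S,4S)-18-[4-(benzyloxy)phenyl]-4-hydroxy-3-[(4-methoxybenzyl)oxy]-4-methyl-6-methyleneoctadecanoate; partly cyclised to 16)
Conditions: (a) 6, Zn dust (activated with TMSCl/BrCH2CH2Br), LiCl, THF, 25 °C → allylzinc; (b) add 14, THF, −20 °C → rt
Reagents that add atoms: none beyond reactant 6
Why: Cram-chelate addition; Zn bridges the ketone O and the PMB ether O, and the allyl group adds from the face bearing H rather than CH2CO2Me, giving the (3S,4S) tertiary alcohol with the new CH2 cis to the PMB-oxy group in the lactone. Allylzinc does not attack the ester or the symmetric 2-substituted allyl unit regiochemically.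

**Step 10**
Reactants: 15
Product: 16 ((4S,5S)-5-{2-[12-(4-benzyloxyphenyl)dodecyl]allyl}-4-[(4-methoxybenzyl)oxy]-5-methyldihydrofuran-2(3H)-one)
Conditions: PPTS (0.2 equiv), PhMe, 60 °C, 3 h
Reagents that add atoms: none (MeOH is lost)
Why: Acid-catalysed 5-exo γ-lactonisation of the tertiary alcohol onto the methyl ester; no stereocentre is touched, and mild PPTS leaves the PMB ether and the alkene intact.

**Step 11**
Reactants: 16
Product: 17 ((4S,5S)-5-{2-[12-(4-benzyloxyphenyl)dodecyl]allyl}-4-hydroxy-5-methyldihydrofuran-2(3H)-one)
Conditions: DDQ (1.2 equiv), CH2Cl2/pH 7 buffer 18:1, 0 °C, 1 h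
Reagents that add atoms: none
Why: Oxidative PMB cleavage is much faster than DDQ attack on the aryl benzyl ether or the 1,1-disubstituted alkene, and it avoids the base that would eliminate the β-OH.

**Step 12**
Reactants: 17
Product: 18 ((2S,3aS,6aS)-2-[12-(4-benzyloxyphenyl)dodecyl]-2,3a-dimethyltetrahydrofuro[3,2-b]furan-5(2H)-one)
Conditions: Co(salen) (3,5-di-tBu, trans-cyclohexanediamine; 5 mol%, enantiomer chosen to give 18), N-fluoro-2,4,6-trimethylpyridinium triflate (1.5 equiv), PhSiH3 (1.5 equiv), PhCF3, 25 °C
Reagents that add atoms: none (only H is added, from the silane)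
Why: Proposed new method: Co–H hydrogen-atom transfer to the 1,1-disubstituted alkene gives a tertiary radical. Capture by the chiral Co(salen) and oxidation to an alkyl–Co(IV) (cation-like) species is followed by intramolecular SN2-type displacement by the cis 4-OH, forming the 2,2-dialkyl THF. The ring fusion must be cis because the OH and the allyl CH2 are cis on the lactone, and the chiral salen pocket should discriminate Me from CH2R at the remote tertiary carbon, where substrate bias is negligible. This is closest to Co(salen)/N-fluoropyridinium/silane Markovnikov hydroalkoxylation of alkenols; what is new is catalyst-controlled diastereoselection on a β-oxy-lactone substrate with dialkyl discrimination.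

**Step 13**
Reactants: 18
Product: 19 (plakortone N)
Conditions: H2 (1 atm), 10% Pd/C, EtOAc/MeOH, rt
Reagents that add atoms: none (only H is added)
Why: Hydrogenolysis of the aryl benzyl ether; the lactone and the THF ether are stable and no alkene remains.

## Compound list
1 | 11-bromoundecan-1-ol | OCCCCCCCCCCCBr | starting material
2 | 1-(benzyloxy)-4-bromobenzene | Brc1ccc(OCc2ccccc2)cc1 | starting material
3 | 11-[4-(benzyloxy)phenyl]undecan-1-ol | OCCCCCCCCCCCc1ccc(OCc2ccccc2)cc1 | intermediate
4 | 1-(benzyloxy)-4-(11-bromoundecyl)benzene | BrCCCCCCCCCCCc1ccc(OCc2ccccc2)cc1 | intermediate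
5 | 3-chloro-2-(chloromethyl)prop-1-ene | C=C(CCl)CCl | starting material
6 | 1-(benzyloxy)-4-[13-(chloromethyl)tetradec-13-en-1-yl]benzene | C=C(CCl)CCCCCCCCCCCCc1ccc(OCc2ccccc2)cc1 | intermediate
7 | methacrolein | C=C(C)C=O | starting material
8 | (−)-B-allyldiisopinocampheylborane (from (+)-α-pinene; pinane stereodescriptors omitted) | C=CCB(C1CC2CC(C1C)C2(C)C)C1CC2CC(C1C)C2(C)C | starting material (reagent)
9 | (S)-2-methylhexa-1,5-dien-3-ol | C=C(C)[C@@H](O)CC=C | intermediate
10 | 4-methoxybenzyl chloride | COc1ccc(CCl)cc1 | starting material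
11 | PMB ether of 9 | C=C(C)[C@@H](OCc1ccc(OC)cc1)CC=C | intermediate
12 | (S)-3-[(4-methoxybenzyl)oxy]-4-oxopentanal | CC(=O)[C@@H](OCc1ccc(OC)cc1)CC=O | intermediate
13 | (S)-3-[(4-methoxybenzyl)oxy]-4-oxopentanoic acid | CC(=O)[C@@H](OCc1ccc(OC)cc1)CC(=O)O | intermediate
14 | methyl (S)-3-[(4-methoxybenzyl)oxy]-4-oxopentanoate | CC(=O)[C@@H](OCc1ccc(OC)cc1)CC(=O)OC | intermediate
15 | methyl (3S,4S)-18-[4-(benzyloxy)phenyl]-4-hydroxy-3-[(4-methoxybenzyl)oxy]-4-methyl-6-methyleneoctadecanoate | COC(=O)C[C@H](OCc1ccc(OC)cc1)[C@@](C)(O)CC(=C)CCCCCCCCCCCCc1ccc(OCc2ccccc2)cc1 | intermediate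
16 | (4S,5S)-lactone, PMB ether, alkene chain | C[C@@]1(CC(=C)CCCCCCCCCCCCc2ccc(OCc3ccccc3)cc2)OC(=O)C[C@@H]1OCc1ccc(OC)cc1 | intermediate
17 | (4S,5S)-4-hydroxy lactone | C[C@@]1(CC(=C)CCCCCCCCCCCCc2ccc(OCc3ccccc3)cc2)OC(=O)C[C@@H]1O | intermediate
18 | bicyclic O-benzyl plakortone N | C[C@]1(CCCCCCCCCCCCc2ccc(OCc3ccccc3)cc2)C[C@]2(C)OC(=O)C[C@@H]2O1 | intermediate
19 | plakortone N | C[C@]1(CCCCCCCCCCCCc2ccc(O)cc2)C[C@]2(C)OC(=O)C[C@@H]2O1 | target

Total step count: 13.
Longest linear sequence: 10 steps (Steps 4–13, from methacrolein).

## Three steps most likely to fail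
1. **Step 12 (proposed new HAT hydroalkoxylation).** The C-1 diastereoselectivity (Me vs CH2R) may be poor, or alkene isomerisation and hydration may compete.
   Fallback (known chemistry): 5-exo iodoetherification of 17 with NIS, which puts CH2I on the quaternary carbon. Then reduce with Bu3SnH/AIBN to the methyl group and separate the C-1 epimers by preparative HPLC.
2. **Step 9 (chelation-controlled allylzinc addition).** Diastereoselectivity may be low, or the hindered 2-substituted allylzinc may give poor conversion.
   Fallback: add the smaller 2-bromoallylzinc/indium reagent (from 2,3-dibromopropene) under the same chelation control. Then install the chain after the Ca stereocentre is set, by B-alkyl Suzuki coupling of the vinyl bromide with the 9-BBN adduct of 11-(4-benzyloxyphenyl)undec-1-ene.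
3. **Step 6 (double Lemieux–Johnson cleavage to the β-alkoxy keto-aldehyde).** The intermediate may undergo E1cB elimination or PMB oxidation.
   Fallback: build ketone 14 from (S)-3-hydroxy-γ-butyrolactone. Protect as the PMB ether, open with AlMe3/MeNHOMe·HCl, oxidise the primary alcohol (DMP), add MeMgBr, and oxidise again (DMP) to the Weinreb keto-amide. Carry the amide through the allylation and close the lactone with acid.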